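Labdane numbering is used throughout: ring A = C1–C5 and C10, ring B = C5–C10, C17 on C8, C18/C19 on C4, C20 on C10, side chain C11–C16.

## Analysis of the target

- **Ring system.** The target is a 9α,13;15,16-diepoxylabd-14-ene. It is a trans-decalin carrying two spiro centres: C9 (decalin/tetrahydrofuran) and C13 (tetrahydrofuran/2,3-dihydrofuran).
- **Stereocentres.** There are eight (3S,4S,5S,6S,8S,9R,10S,13R). In ring terms these are 3β-OAc (equatorial), 4β-CH2OAc (C19, axial), 5α-H, 6β-OH (axial), 8α-Me (equatorial), 9α-O (axial), 10β-Me (axial), and C13 with C14 on the C10 side of the tetrahydrofuran.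
- **Hardest carbon.** C9 is fully substituted (O, C8, C10, C11) and sits next to quaternary C10. Its oxygen lies on the α face, which is also the face from which a carbon nucleophile would attack a C9 ketone.
- **Second hard point.** The 6β-OH is syn-axial to both C19 and C20. It is the less stable epimer, and electrophilic oxidation of a 7-ketone enolate cannot deliver it because that oxidation arrives from the α face.
- **Sensitive groups.**
  - The C14=C15 enol ether opens to a furan with acid.
  - The C7 ketone is β to the C9–O bond, so E1cB loss of the ether is possible.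
  - The α-ketol is sensitive to base.
  - Two acetates must coexist with a free secondary alcohol.
- **Feature the plan is built on.** O6 and O9 stand 1,4 across ring B, on C6 and C9, and flank C7(=O)–C8(Me). This is the retron of a dioxygen [4+2] addition to a C6=C7(O)–C8=C9 diene.

## Retrosynthetic reasoning

**30 ⇒ 29 (two O–acyl bonds).** The acetates go on last. In triol 29 the primary C19-OH and the equatorial 3β-OH are accessible. The 6β-OH is shielded by C19 and C20, so the substitution pattern of the target is the intrinsic acylation pattern. The basic conditions do not harm the enol ether.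

**29 ⇒ 28 (O16–C15).** The acid-labile dihydrofuran is opened to a homopropargylic alcohol. The forward reaction is an endo cycloisomerisation through a metal vinylidene under neutral or basic conditions. The enol ether then has to survive only one further step.

**28 ⇒ 27 ⇒ 26 (C8–H, C6–H, C19 oxidation level).** The 7-ketone is kept masked as its C7=C8 silyl enol ether, and C6 is carried as a ketone. Hydride can reach C6 only from the α face, which gives the axial 6β-OH. The same reduction turns the C19 ester into CH2OH and releases the auxiliary. The β-alkoxy ketone and C8-H appear only on desilylation.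

**26 ⇒ 25 (O9–C13).** The tetrahydrofuran is cut at C13, not at C9. An enantiopure 2,2-disubstituted epoxide is opened 5-exo with inversion by the 9α-OH. C13 is therefore set by reagent control, independently of the decalin, and C16-OH is released unprotected.

**25 ⇒ 23 (C6–O and C9–O, key step).** Both oxygens are removed together. Photooxygenation of the ring-B silyloxydiene 23, followed by base-induced opening of endoperoxide 24, has four jobs:
- put both oxygens on the α face;
- fix C9;
- turn C6 into the ketone;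
- leave O7 masked.

The precursor has no stereocentre at C6, C8 or C9.

**23 ⇒ 22 ⇒ 21 (O7).** The diene comes from cross-conjugated enolisation of enone 22. Enone 22 comes from allylic oxidation of the tetrasubstituted alkene 21.

**21 ⇒ 13 + 19 (C9–C11).** The side chain is joined at an sp2 carbon by sp2–sp3 cross-coupling. No facial question arises at C9 at this stage. Fragment 19 goes back to 14 and 15 through an asymmetric epoxidation that sets C13.

**13 ⇒ 10 ⇒ 8 (C4–C5 and C9–C10).** The decalin, with the 3-oxo/4β-ester/4α-methyl pattern of ring A, is unfolded to acyclic β-keto ester 8. A radical bicyclisation ending on the nitrile gives the hindered C9 ketone directly. That ketone is distinguishable from the C3 ketone.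

**8 ⇒ 3 + 7.** Dianion alkylation joins the auxiliary-bearing C4/C3/C2 unit to an allylic bromide made from 4 in three steps.

## Alternatives that were turned down

**Alternative 1: (textbook) C9–C11 by 1,2-addition.** (S)-Wieland–Miescher ketone A1 would be elaborated to decalone A2. 2-(3-Furyl)ethyllithium would then be added, and the furan converted through a butenolide and oxa-Michael closure.
- The nucleophile would approach C9 anti to the axial C20, that is, from the α face. This gives the 9β-carbinol A3 with the wrong C9.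
- All three ring-B oxygens would need separate sequences.
- Enolate oxidation of a 7-ketone places O6 on the α face.
- The functional-group steps would far outnumber the bond-forming ones.

**Alternative 2: C4–C5 and C9–C10 by a polarity-alternating radical bicyclisation.** A β-keto ester radical would end on a 2-alkylidene-tetrahydrofuran vinylogous ester and give 7-ketone A4 in one step.
- The second closure joins a tertiary radical to a tetrasubstituted, donor-deactivated alkene carbon.
- The in-chain carbonyl must sit at C7, so the product is a base-labile β-alkoxy ketone.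
- Its C6 can only be oxidised from the α face. Correcting this costs more steps than the cascade saves.
- The C3 ketone is not distinguishable from the C7 ketone.

**Alternative 3: O13–C9 by oxidative dearomatisation.** A 4-substituted 3,5-dimethylphenol would give spirodienone A5, which already holds the 6-oxo-Δ7 unit.
- The two dienone arms differ only through remote C13, so the C9/C13 relation and the absolute sense of the decalin are not controlled.
- Ring A would have to be annulated onto a β-methyl enone carbon (C10) next to the spiro centre.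
- Any C6-reduced dienol would rearomatise by loss of the C9–O bond.

Key step: step 17

Assumption: the (1R,2S,5R) auxiliary 1 is taken to shield the face of the C4 radical that would lead to the ent-decalin. If the sense is the opposite, its enantiomer is used with no other change.

## Route

Step 1
Reactants: 1 (−)-8-phenylmenthol; 2 methyl 2-methyl-3-oxobutanoate
Product: 3 (−)-8-phenylmenthyl 2-methyl-3-oxobutanoate
Conditions: DMAP (cat.), toluene, reflux, distil off MeOH
Reagents that add atoms: none
Why: Transesterification of a β-keto ester through its acylketene, driven by removal of methanol; the α-centre is configurationally labile and irrelevant.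

Step 2
Reactants: 4 6-methylhept-5-en-2-one
Product: 5 2,6-dimethylhept-5-enenitrile (racemic)
Conditions: TosMIC, t-BuOK, EtOH (1 equiv), DME, 0 °C to rt
Reagents that add atoms: TosMIC, Cc1ccc(cc1)S(=O)(=O)C[N+]#[C-]
Why: Van Leusen reductive cyanation turns the ketone into the homologous nitrile (C9); the new centre (C8) is erased in step 9, so no control is needed.

Step 3
Reactants: 5 nitrile
Product: 6 (E)-7-hydroxy-2,6-dimethylhept-5-enenitrile
Conditions: SeO2 (cat.), t-BuOOH, CH2Cl2, rt
Reagents that add atoms: tert-butyl hydroperoxide, CC(C)(C)OO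
Why: The Sharpless–Umbreit allylic oxidation (ene, then [2,3]) attacks the E-methyl of the isopropylidene group only; this fixes the E-alkene needed for the trans-decalin.

Step 4
Reactants: 6 allylic alcohol
Product: 7 (E)-7-bromo-2,6-dimethylhept-5-enenitrile
Conditions: CBr4, PPh3, CH2Cl2, 0 °C
Reagents that add atoms: carbon tetrabromide, BrC(Br)(Br)Br
Why: The Appel reaction of a primary allylic alcohol proceeds without allylic shift or loss of alkene geometry.

Step 5
Reactants: 3 auxiliary β-keto ester; 7 allylic bromide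
Product: 8 (−)-8-phenylmenthyl (E)-10-cyano-2,6-dimethyl-3-oxoundec-6-enoate
Conditions: NaH, then n-BuLi, THF, 0 °C; 7, −78 to 0 °C; AcOH quench
Reagents that add atoms: none
Why: Weiler dianion alkylation takes place at the terminal (γ) carbon with a reactive allylic bromide and forms C1–C2; the nitrile is much less acidic and less electrophilic than the reacting partners.

Step 6
Reactants: 8 cyano-ene β-keto ester
Product: 10 trans-decalin diketo ester (3,9-dioxo, 4β-CO2R*, 4α-Me, 5α-H, 8α-Me, 10β-Me), via C9 ketimine 9 (not isolated)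
Conditions: Mn(OAc)3·2H2O (2.2 equiv), Yb(OTf)3, EtOH, 0 °C to rt; aq. work-up
Reagents that add atoms: water, O
Why: This is a Mn(III)-based oxidative radical tandem cyclisation: the electrophilic C4 radical closes 6-endo on C5 of the E-alkene, the tertiary C10 radical closes 6-exo on the nitrile, and the iminyl radical takes H from ethanol before hydrolysis. The chair–chair array gives the trans fusion with axial C20 and places the flat ester axial (C19) and the methyl equatorial. The auxiliary's phenyl group blocks one face of the chelated dicarbonyl radical and so sets the absolute sense; C8 equilibrates to equatorial.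

Step 7
Reactants: 10 diketo ester
Product: 11 3β-hydroxy-9-ketone
Conditions: NaBH4, MeOH/CH2Cl2, −40 °C
Reagents that add atoms: none
Why: The C9 ketone is flanked by quaternary C10 and tertiary C8 and is much slower than C3; axial (α) hydride attack at C3, opposite the axial ester, gives the equatorial 3β-alcohol.

Step 8
Reactants: 11 hydroxy ketone
Product: 12 3β-TBS ether
Conditions: TBSOTf, 2,6-lutidine, CH2Cl2, 0 °C
Reagents that add atoms: TBSOTf, CC(C)(C)[Si](C)(C)OS(=O)(=O)C(F)(F)F
Why: Standard silylation of a hindered secondary alcohol; lutidine is too weak a base to enolise the C9 ketone.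

Step 9
Reactants: 12 ketone
Product: 13 C9 enol triflate (Δ8(9))
Conditions: KHMDS, THF, −78 to 0 °C; PhNTf2
Reagents that add atoms: N-phenylbis(trifluoromethanesulfonimide), O=S(=O)(N(c1ccccc1)S(=O)(=O)C(F)(F)F)C(F)(F)F
Why: C10 is quaternary and the ester has no α-hydrogen, so enolisation can only go towards C8; O-triflation gives a single tetrasubstituted enol triflate and erases C8.

Step 10
Reactants: 14 2-bromoprop-2-en-1-ol; 15 (triisopropylsilyl)acetylene
Product: 16 2-methylidene-4-(triisopropylsilyl)but-3-yn-1-ol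
Conditions: PdCl2(PPh3)2 (cat.), CuI (cat.), Et3N, rt
Reagents that add atoms: none
Why: Sonogashira coupling of a vinyl bromide joins C13–C14; the free allylic alcohol is tolerated.

Step 11
Reactants: 16 enynol
Product: 17 (R)-[2-(triisopropylsilylethynyl)oxiran-2-yl]methanol
Conditions: Ti(Oi-Pr)4 (cat.), D-(−)-diethyl tartrate (cat.), t-BuOOH, 4 Å MS, CH2Cl2, −20 °C
Reagents that add atoms: tert-butyl hydroperoxide, CC(C)(C)OO
Why: Sharpless asymmetric epoxidation of a 2-substituted allylic alcohol. The (−)-tartrate delivers oxygen to the face opposite to the one that gives the (S)-2-substituted glycidols with the (+)-tartrate, which sets C13.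

Step 12
Reactants: 17 epoxy alcohol
Product: 18 (S)-epoxy aldehyde
Conditions: Dess–Martin periodinane, CH2Cl2, 0 °C
Reagents that add atoms: none
Why: Mild oxidation; the α-carbon is quaternary, so it cannot epimerise (the descriptor changes by priority only).

Step 13
Reactants: 18 epoxy aldehyde
Product: 19 (S)-2-ethenyl-2-(triisopropylsilylethynyl)oxirane
Conditions: Ph3PCH3Br, KHMDS, THF, −78 to 0 °C
Reagents that add atoms: methyltriphenylphosphonium bromide, C[P+](c1ccccc1)(c1ccccc1)c1ccccc1.[Br-]
Why: Wittig methylenation adds C11; epoxide and silyl alkyne are inert to the non-stabilised ylide at low temperature.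

Step 14
Reactants: 19 vinyl epoxide; 13 enol triflate
Product: 21 Δ8(9)-labdene with the C13–C16 epoxide side chain, via B-alkyl-9-BBN adduct 20 (not isolated)
Conditions: 9-BBN, THF, rt; then 13, PdCl2(dppf) (cat.), AsPh3 (cat.), Cs2CO3, DMF/H2O, 50 °C
Reagents that add atoms: none
Why: 9-BBN adds to the monosubstituted alkene much faster than to the bulky silyl alkyne and places boron on C11. The B-alkyl Suzuki–Miyaura coupling then forms C9–C11 at an sp2 carbon, so no stereochemical question arises.

Step 15
Reactants: 21 tetrasubstituted alkene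
Product: 22 Δ8(9)-7-ketone
Conditions: Rh2(cap)4 (cat.), t-BuOOH (aq.), K2CO3 (cat.), CH2Cl2, rt
Reagents that add atoms: tert-butyl hydroperoxide, CC(C)(C)OO
Why: In this catalytic allylic oxidation by peroxyl radicals, the ring C7–H (axial, aligned with the π bond) should be abstracted in preference to C11–H, which is buried between C1 and C20, and to the primary C17–H.

Step 16
Reactants: 22 enone
Product: 23 7-(TBS-oxy)-6,8(9)-diene
Conditions: LDA, THF, −78 °C; TBSCl, DMPU, −78 to 0 °C
Reagents that add atoms: TBSCl, CC(C)(C)[Si](C)(C)Cl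
Why: Kinetic deprotonation of an enone by a lithium amide takes place at the α′ position (C6) and gives the cross-conjugated dienolate; O-silylation gives the homoannular 2-silyloxydiene.

Step 17
Reactants: 23 silyloxydiene
Product: 25 9α-hydroxy-7-(TBS-oxy)-7-en-6-one, via 6α,9α-endoperoxide 24 (not isolated)
Conditions: O2, tetraphenylporphyrin (cat.), hν, CH2Cl2, −78 °C; then Et3N (cat.), −78 to 0 °C
Reagents that add atoms: dioxygen, O=O
Why: Ring B holds an s-cis, electron-rich homoannular diene, the substrate class in which singlet-oxygen [4+2] addition outruns the ene reaction; the closest known cases are 2-silyloxycyclohexa-1,3-dienes and steroidal 5,7-dienes. The concerted suprafacial addition forms C6–O and C9–O together and closes a 2,3-dioxabicyclo[2.2.2]oct-5-ene (24). The β face is closed at both termini (C20 beside C9; the axial C19 ester and C20 above C6), so both oxygens arrive from the α face; this fixes tetrasubstituted C9 with O axial and C11 equatorial. The Kornblum–DeLaMare opening has only one course, because C6 carries the only hydrogen next to the peroxide: the amine removes H6, the O–O bond breaks, C6 becomes the ketone and O9 the tertiary alcohol. The silyl enol ether ends up as the C7=C8 bridge alkene, so the 7-ketone stays masked and no β-alkoxy ketone is exposed to base. C5, now α to a ketone, is held in the more stable trans fusion. Silyl alkyne, epoxide, ester and silyl ether do not react with singlet oxygen.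

Step 18
Reactants: 25 hydroxy epoxide
Product: 26 9α,13-epoxy (spiro-tetrahydrofuran) 16-alcohol
Conditions: camphorsulfonic acid (cat.), CH2Cl2, 0 °C
Reagents that add atoms: none
Why: Acid-catalysed 5-exo-tet opening of a 4,5-epoxy alcohol at the more substituted carbon. The alkynyl group disfavours a free cation, so the opening should be invertive, turning (S)-C13 into the (R)-C13 of the target and freeing C16-OH.

Step 19
Reactants: 26 keto ester
Product: 27 6β,16,19-triol (7-silyl enol ether and 3-TBS ether retained)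
Conditions: LiAlH4, THF, 0 to 40 °C; Rochelle salt work-up
Reagents that add atoms: none
Why: 1,2-Reduction of the β,β-disubstituted 2-silyloxyenone from the only open (α) face gives the axial 6β-alcohol. The same reagent reduces the neopentyl ester to C19H2OH and returns auxiliary 1.

Step 20
Reactants: 27 tris-silyl compound
Product: 28 3β,6β,16,19-tetrahydroxy-7-ketone with terminal alkyne
Conditions: TBAF, AcOH (1:1), THF, 0 °C to rt
Reagents that add atoms: none
Why: Buffered fluoride removes the O-TBS, enol-TBS and C-TIPS groups. The enol is protonated at once by acetic acid, and C8 settles as the equatorial 8α-methyl epimer, which avoids the syn-axial contact with C20.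

Step 21
Reactants: 28 alkynol
Product: 29 9α,13;15,16-diepoxylabd-14-ene-3β,6β,19-triol-7-one
Conditions: (Et3N)Mo(CO)5 (cat., from Mo(CO)6, hν), Et3N, Et2O, rt
Reagents that add atoms: none
Why: McDonald endo cycloisomerisation of a 3-butyn-1-ol: O16 adds to the metal vinylidene carbon C15 and gives the 2,3-dihydrofuran under basic conditions. No other hydroxyl can reach the alkyne.

Step 22
Reactants: 29 triol
Product: 30 target
Conditions: Ac2O (2.5 equiv), pyridine, DMAP (cat.), 0 °C
Reagents that add atoms: acetic anhydride, CC(=O)OC(C)=O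
Why: The primary C19-OH and the equatorial 3β-OH acylate; the 6β-OH, syn-axial to C19 and C20 and hydrogen-bonded to the ketone, does not. The medium is basic, so the enol ether is safe.

## Compound list

1 | (−)-8-phenylmenthol, (1R,2S,5R)-5-methyl-2-(2-phenylpropan-2-yl)cyclohexan-1-ol | O[C@@H]1C[C@H](C)CC[C@H]1C(C)(C)c1ccccc1 | starting material
2 | methyl 2-methyl-3-oxobutanoate | COC(=O)C(C)C(C)=O | starting material
3 | (−)-8-phenylmenthyl 2-methyl-3-oxobutanoate (both α-epimers) | CC(=O)C(C)C(=O)O[C@@H]1C[C@H](C)CC[C@H]1C(C)(C)c1ccccc1 | intermediate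
4 | 6-methylhept-5-en-2-one | CC(=O)CCC=C(C)C | starting material
5 | 2,6-dimethylhept-5-enenitrile (racemic) | CC(C#N)CCC=C(C)C | intermediate
6 | (E)-7-hydroxy-2,6-dimethylhept-5-enenitrile | CC(C#N)CC/C=C(\C)CO | intermediate
7 | (E)-7-bromo-2,6-dimethylhept-5-enenitrile | CC(C#N)CC/C=C(\C)CBr | intermediate
8 | (−)-8-phenylmenthyl (E)-10-cyano-2,6-dimethyl-3-oxoundec-6-enoate (epimers at C2 and C10) | CC(C#N)CC/C=C(\C)CCC(=O)C(C)C(=O)O[C@@H]1C[C@H](C)CC[C@H]1C(C)(C)c1ccccc1 | intermediate
9 | C9 ketimine of 10 | O=C(O[C@@H]3C[C@H](C)CC[C@H]3C(C)(C)c3ccccc3)[C@@]1(C)C(=O)CC[C@@]2(C)[C@H]1CCC(C)C2=N | intermediate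
10 | trans-decalin 3,9-diketo 19-ester (4β-CO2R*, 4α-Me, 5α-H, 8α-Me, 10β-Me) | O=C(O[C@@H]3C[C@H](C)CC[C@H]3C(C)(C)c3ccccc3)[C@@]1(C)C(=O)CC[C@@]2(C)[C@H]1CC[C@@H](C)C2=O | intermediate
11 | 3β-hydroxy-9-keto ester | O=C(O[C@@H]3C[C@H](C)CC[C@H]3C(C)(C)c3ccccc3)[C@@]1(C)[C@@H](O)CC[C@@]2(C)[C@H]1CC[C@@H](C)C2=O | intermediate
12 | 3β-TBS-oxy-9-keto ester | O=C(O[C@@H]3C[C@H](C)CC[C@H]3C(C)(C)c3ccccc3)[C@@]1(C)[C@@H](O[Si](C)(C)C(C)(C)C)CC[C@@]2(C)[C@H]1CC[C@@H](C)C2=O | intermediate
13 | C9 enol triflate, Δ8(9) | O=C(O[C@@H]3C[C@H](C)CC[C@H]3C(C)(C)c3ccccc3)[C@@]1(C)[C@@H](O[Si](C)(C)C(C)(C)C)CC[C@@]2(C)[C@H]1CCC(C)=C2OS(=O)(=O)C(F)(F)F | intermediate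
14 | 2-bromoprop-2-en-1-ol | OCC(Br)=C | starting material
15 | (triisopropylsilyl)acetylene | C#C[Si](C(C)C)(C(C)C)C(C)C | starting material
16 | 2-methylidene-4-(triisopropylsilyl)but-3-yn-1-ol | OCC(=C)C#C[Si](C(C)C)(C(C)C)C(C)C | intermediate
17 | (R)-[2-(triisopropylsilylethynyl)oxiran-2-yl]methanol | OC[C@]1(C#C[Si](C(C)C)(C(C)C)C(C)C)CO1 | intermediate
18 | (S)-2-(triisopropylsilylethynyl)oxirane-2-carbaldehyde | O=C[C@]1(C#C[Si](C(C)C)(C(C)C)C(C)C)CO1 | intermediate
19 | (S)-2-ethenyl-2-(triisopropylsilylethynyl)oxirane | C=C[C@]1(C#C[Si](C(C)C)(C(C)C)C(C)C)CO1 | intermediate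
20 | B-alkyl-9-BBN adduct of 19 (boron on C11) | C1CC2CCCC(C1)B2CC[C@]1(C#C[Si](C(C)C)(C(C)C)C(C)C)CO1 | intermediate
21 | Δ8(9)-labdene, (13S)-13,16-epoxide, 14-yne-TIPS, 3β-OTBS, 19-ester | O=C(O[C@@H]3C[C@H](C)CC[C@H]3C(C)(C)c3ccccc3)[C@@]1(C)[C@@H](O[Si](C)(C)C(C)(C)C)CC[C@@]2(C)[C@H]1CCC(C)=C2CC[C@]1(C#C[Si](C(C)C)(C(C)C)C(C)C)CO1 | intermediate
22 | Δ8(9)-7-ketone | O=C(O[C@@H]3C[C@H](C)CC[C@H]3C(C)(C)c3ccccc3)[C@@]1(C)[C@@H](O[Si](C)(C)C(C)(C)C)CC[C@@]2(C)[C@H]1CC(=O)C(C)=C2CC[C@]1(C#C[Si](C(C)C)(C(C)C)C(C)C)CO1 | intermediate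
23 | 7-(TBS-oxy)-6,8(9)-diene | O=C(O[C@@H]3C[C@H](C)CC[C@H]3C(C)(C)c3ccccc3)[C@@]1(C)[C@@H](O[Si](C)(C)C(C)(C)C)CC[C@@]2(C)[C@H]1C=C(O[Si](C)(C)C(C)(C)C)C(C)=C2CC[C@]1(C#C[Si](C(C)C)(C(C)C)C(C)C)CO1 | intermediate
24 | 6α,9α-epidioxy-7-(TBS-oxy)-7-ene | O=C(O[C@@H]3C[C@H](C)CC[C@H]3C(C)(C)c3ccccc3)[C@@]1(C)[C@@H](O[Si](C)(C)C(C)(C)C)CC[C@@]2(C)[C@H]1[C@H]3OO[C@]2(CC[C@]1(C#C[Si](C(C)C)(C(C)C)C(C)C)CO1)C(C)=C3O[Si](C)(C)C(C)(C)C | intermediate
25 | 9α-hydroxy-7-(TBS-oxy)-7-en-6-one | O=C(O[C@@H]3C[C@H](C)CC[C@H]3C(C)(C)c3ccccc3)[C@@]1(C)[C@@H](O[Si](C)(C)C(C)(C)C)CC[C@@]2(C)[C@H]1C(=O)C(O[Si](C)(C)C(C)(C)C)=C(C)[C@]2(O)CC[C@]1(C#C[Si](C(C)C)(C(C)C)C(C)C)CO1 | intermediate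
26 | (13R)-9α,13-epoxy-16-hydroxy-7-(TBS-oxy)-7-en-6-one | O=C(O[C@@H]3C[C@H](C)CC[C@H]3C(C)(C)c3ccccc3)[C@@]1(C)[C@@H](O[Si](C)(C)C(C)(C)C)CC[C@@]2(C)[C@H]1C(=O)C(O[Si](C)(C)C(C)(C)C)=C(C)[C@]21CC[C@](CO)(C#C[Si](C(C)C)(C(C)C)C(C)C)O1 | intermediate
27 | 6β,16,19-triol, 7-silyl enol ether, 3β-OTBS | OC[C@@]1(C)[C@@H](O[Si](C)(C)C(C)(C)C)CC[C@@]2(C)[C@H]1[C@H](O)C(O[Si](C)(C)C(C)(C)C)=C(C)[C@]21CC[C@](CO)(C#C[Si](C(C)C)(C(C)C)C(C)C)O1 | intermediate
28 | 9α,13-epoxy-3β,6β,16,19-tetrahydroxylabd-14-yn-7-one | OC[C@@]1(C)[C@@H](O)CC[C@@]2(C)[C@H]1[C@H](O)C(=O)[C@@H](C)[C@]21CC[C@](CO)(C#C)O1 | intermediate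
29 | 9α,13;15,16-diepoxy-3β,6β,19-trihydroxylabd-14-en-7-one | OC[C@@]1(C)[C@@H](O)CC[C@@]2(C)[C@H]1[C@H](O)C(=O)[C@@H](C)[C@]21CC[C@]2(C=COC2)O1 | intermediate
30 | 3β,19-diacetoxy-9α,13;15,16-diepoxy-6β-hydroxylabd-14-en-7-one (CNP0317137.1) | CC(=O)OC[C@@]1(C)[C@@H](OC(C)=O)CC[C@@]2(C)[C@H]1[C@H](O)C(=O)[C@@H](C)[C@]21CC[C@]2(C=COC2)O1 | target

## Step count and least certain steps

Total: 22 steps. Longest linear sequence: 17 steps (steps 2–9 and 14–22).

**Step 17 (key step).**
- Most likely failure: the ene reaction at the tetrasubstituted C8=C9 (abstraction from C11 or C17) competes with the cycloaddition, or removal of the bridgehead H6 in 24 is slow and silyl transfer to the peroxide intervenes.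
- Fallback: O9 and O6 are introduced separately, starting from 22.
  - Nucleophilic epoxidation (t-BuOOH, DBU) from the α face gives the 8α,9α-epoxy ketone F1.
  - SmI2/MeOH at low temperature cleaves only the Cα–O bond to give the 9α-hydroxy ketone F2.
  - Acid closes the spiro ether to give F3.
  - Kinetic silyl enol ether formation and dimethyldioxirane give the 6-hydroxy ketone F4. Its C6 configuration is irrelevant.
  - Dess–Martin oxidation gives the 6,7-dione F5.
  - TBSOTf/Et3N silylates the more accessible C7=C8 enol, and the route is rejoined at 26.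

**Step 6.**
- Most likely failure: Mn(III) oxidises the tertiary C10 radical to the cation faster than the slow 6-exo addition to the nitrile, so the sequence stops at monocyclic alkenes. Facial control by the auxiliary may also be incomplete.
- Fallback: the radical is generated reductively. Compound 8 is brominated at C4 (NBS, Mg(ClO4)2) to give the tertiary α-bromo β-keto ester F6. This is cyclised with (Me3Si)3SiH/AIBN under slow addition, where nothing oxidises the tertiary radical. The route passes through 9 and, after hydrolysis, rejoins at 10.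

**Step 15.**
- Most likely failure: abstraction at C11 instead of C7, which gives the 11-ketone or mixtures.
- Fallback: the oxidation is done before C11 exists. Enol triflate 13 is oxidised under the same catalysis to the β-triflyloxy enone F7. As a vinylogous acyl triflate, F7 also undergoes oxidative addition more readily. Coupling with 20 gives 22 directly.

**Step 16.**
- Most likely failure: the axial H6β is shielded by C19 and C20, so γ-deprotonation (C11 or C17) gives an extended dienolate.
- Fallback: enone 22 is dehydrogenated with IBX to the Δ5,8-dien-7-one F8. Rhodium-catalysed 1,4-hydrosilylation with t-BuMe2SiH delivers hydride to C5 from the α face and gives the C6=C7 silyl enol ether regiospecifically, rejoining at 23.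

**Step 20.**
- Most likely failure: the transient C7–C8 enolate expels the C9 alkoxide (E1cB), or the α-ketol equilibrates at C6.
- Fallback: the O–Si bonds are cleaved under acid first. Aqueous HF in MeCN protonates C8 directly and gives the TIPS-alkyne tetraol ketone F9. The C–Si bond is then cleaved with AgF in MeCN followed by dilute acid, rejoining at 28.

## Further compounds

F1 | step 17 | 8α,9α-epoxy-7-ketone | O=C(O[C@@H]3C[C@H](C)CC[C@H]3C(C)(C)c3ccccc3)[C@@]1(C)[C@@H](O[Si](C)(C)C(C)(C)C)CC[C@@]2(C)[C@H]1CC(=O)[C@@]3(C)O[C@@]23CC[C@]1(C#C[Si](C(C)C)(C(C)C)C(C)C)CO1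
F2 | step 17 | 9α-hydroxy-8α-methyl-7-ketone | O=C(O[C@@H]3C[C@H](C)CC[C@H]3C(C)(C)c3ccccc3)[C@@]1(C)[C@@H](O[Si](C)(C)C(C)(C)C)CC[C@@]2(C)[C@H]1CC(=O)[C@@H](C)[C@]2(O)CC[C@]1(C#C[Si](C(C)C)(C(C)C)C(C)C)CO1
F3 | step 17 | 9α,13-epoxy-16-hydroxy-7-ketone | O=C(O[C@@H]3C[C@H](C)CC[C@H]3C(C)(C)c3ccccc3)[C@@]1(C)[C@@H](O[Si](C)(C)C(C)(C)C)CC[C@@]2(C)[C@H]1CC(=O)[C@@H](C)[C@]21CC[C@](CO)(C#C[Si](C(C)C)(C(C)C)C(C)C)O1
F4 | step 17 | 6α-hydroxy-7-ketone | O=C(O[C@@H]3C[C@H](C)CC[C@H]3C(C)(C)c3ccccc3)[C@@]1(C)[C@@H](O[Si](C)(C)C(C)(C)C)CC[C@@]2(C)[C@H]1[C@@H](O)C(=O)[C@@H](C)[C@]21CC[C@](CO)(C#C[Si](C(C)C)(C(C)C)C(C)C)O1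
F5 | step 17 | 6,7-dione | O=C(O[C@@H]3C[C@H](C)CC[C@H]3C(C)(C)c3ccccc3)[C@@]1(C)[C@@H](O[Si](C)(C)C(C)(C)C)CC[C@@]2(C)[C@H]1C(=O)C(=O)[C@@H](C)[C@]21CC[C@](CO)(C#C[Si](C(C)C)(C(C)C)C(C)C)O1
F6 | step 6 | α-bromo β-keto ester of 8 | CC(C#N)CC/C=C(\C)CCC(=O)C(C)(Br)C(=O)O[C@@H]1C[C@H](C)CC[C@H]1C(C)(C)c1ccccc1
F7 | step 15 | 9-triflyloxy-8(9)-en-7-one | O=C(O[C@@H]3C[C@H](C)CC[C@H]3C(C)(C)c3ccccc3)[C@@]1(C)[C@@H](O[Si](C)(C)C(C)(C)C)CC[C@@]2(C)[C@H]1CC(=O)C(C)=C2OS(=O)(=O)C(F)(F)F
F8 | step 16 | Δ5,8(9)-dien-7-one | O=C(O[C@@H]3C[C@H](C)CC[C@H]3C(C)(C)c3ccccc3)[C@@]1(C)[C@@H](O[Si](C)(C)C(C)(C)C)CC[C@@]2(C)C1=CC(=O)C(C)=C2CC[C@]1(C#C[Si](C(C)C)(C(C)C)C(C)C)CO1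
F9 | step 20 | TIPS-alkyne tetraol 7-ketone | OC[C@@]1(C)[C@@H](O)CC[C@@]2(C)[C@H]1[C@H](O)C(=O)[C@@H](C)[C@]21CC[C@](CO)(C#C[Si](C(C)C)(C(C)C)C(C)C)O1
A1 | alternative 1 | (S)-Wieland–Miescher ketone | O=C1CC[C@@]2(C)C(=C1)CCCC2=O
A2 | alternative 1 | methyl 3β-TBS-oxy-8α-methyl-9-oxo decalin-19-oate | COC(=O)[C@@]1(C)[C@@H](O[Si](C)(C)C(C)(C)C)CC[C@@]2(C)[C@H]1CC[C@@H](C)C2=O
A3 | alternative 1 | 9β-hydroxy-9α-[2-(3-furyl)ethyl] adduct (wrong C9) | COC(=O)[C@@]1(C)[C@@H](O[Si](C)(C)C(C)(C)C)CC[C@@]2(C)[C@H]1CC[C@@H](C)[C@@]2(O)CCc1ccoc1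
A4 | alternative 2 | 3,7-dioxo-9α,13-epoxy 19-ester from the vinylogous-ester cascade | COC(=O)[C@@]1(C)C(=O)CC[C@@]2(C)[C@H]1CC(=O)[C@@H](C)[C@]21CC[C@](CO)(C#C)O1
A5 | alternative 3 | 6,10-dimethyl-1-oxaspiro[4.5]deca-6,9-dien-8-one with the C13 substituents | CC1=CC(=O)C=C(C)C12CC[C@](CO)(C#C)O2
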